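All runs are calculated on assumed constants, noise included.

4 questions stood on the east flask, and I answered them from its late readings, of target made and of substrate left alike.

| flask | substrate | reagent | catalyst | temperature | remark | time |
|---|---|---|---|---|---|---|
| east | 1 M | 3 M | 3.1 mM | 100 °C | the very flask that is asked about, followed so far |  |
| south-west | 1 M | 3 M | 1.6 mM | 95 °C | run made earlier |  |
| flask | 1.0 M | 3.00 M | 3.1 mM | 100 °C |  | 2.0 d |

- east (time / h: target / %, substrate / %): 4.00: 69.8, 15.6; 6.00: 76.0, 10.5; 8.00: 78.8, 7.5; 15.0: 80.7, 6.3; 20.0: 80.5, 7.7; 30.0: 81.8, 6.8; 50.0: 80.0, 6.9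
- south-west (time / h: target / %, substrate / %): 0.500: 16.7, 76.1; 1.00: 27.2, 58.3; 1.50: 35.0, 47.5; 2.00: 42.5, 39.3; 2.50: 45.6, 32.7; 3.00: 50.6, 27.8; 4.00: 57.1, 19.9

(scatter of a reading: 1 percentage point)

- Friday's: at 2.0 d raise the temperature by 20 K, then wait 4.0 d
- Tuesday's: change nothing and wait 4.0 d more
- Wednesday's: at 2.0 d add catalyst, 100% of the amount charged, then wait 4.0 d

- the volume of additions can be left aside
- a reading or a percentage of target counts all its forms, free or not

- target, in percent of the substrate first charged, at 2.0 d
- the option that brings most further target ("none" if no option brings more than 2 percentage points) (Friday's / Tuesday's / Wednesday's / none)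
- target present, in percent of the substrate first charged, after Friday's
- target present, in percent of the substrate first charged, after Wednesday's

From 15.0 h to 50.0 h the east readings averaged 80.8% target and 6.93% substrate, so 12.3% of the substrate charged was in neither. I took this missing part as a second product costing one reagent per substrate, which left 2.07 M of reagent. Missing part over substrate left, divided by reagent left, gave 0.860 L mol⁻¹. I called this the holding constant, the missing part per substrate left and per mole per litre of reagent left, an apparent equilibrium constant read from readings with a scatter of 1 percentage point.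

Since those readings did not drift, I expected about 80.8% at 2.0 d and no gain from waiting or from catalyst, with 19.2% of the substrate outside target. The south-west run, still moving at 4.00 h, gave no plateau at a second temperature, so I left the sign of heating open.

The forecast gave 80.7% at 2.0 d, 79.5% after Friday's, 80.8% after Wednesday's and none as best option, holding that “Heating only shifts the equilibrium modestly, direction unknown”.

The east flask gave 81.1% at 2.0 d. Friday's added 7.9 points and reached 89.0%, Tuesday's added 0 points, and Wednesday's added 0 points and stood at 81.1%, so the best option was Friday's.

    substrate + reagent ⇌ target (K = 2.60 L mol⁻¹, k = 0.180 L mol⁻¹ h⁻¹, Ea = 73.0 kJ mol⁻¹, ΔH = 6.00 kJ mol⁻¹)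
    substrate + reagent ⇌ isomer of the product (K = 0.780 L mol⁻¹, k = 0.0920 L mol⁻¹ h⁻¹, Ea = 74.0 kJ mol⁻¹, ΔH = −53.0 kJ mol⁻¹)
    target + catalyst ⇌ isomer of the product + catalyst, rate k3*[catalyst]*[target] forward; the back reaction follows from the equilibrium constant (k = 54.0 L mol⁻¹ h⁻¹, Ea = 73.0 kJ mol⁻¹)
    crystals ⇌ target, rate k4*(cs4 - [target]) while solid is left; crystals form when [target] > cs4 (solubility = 0.390 M, k = 2.80 h⁻¹)
    (constants at 100 °C)

In the east flask half of the crystallising turnover up to 2.0 d was done by 3.19 h, far earlier than the time of looking, and at 2.0 d the backward rate of the step to target stood at 100% of its forward rate. At 480 h target in this flask stood at 81.1%. The holding constant times the reagent and substrate left gives 12.9% for isomer of the product in this flask, which held 11.7%. For the neighbour charged with 0.75 M of reagent it gives 12.2%, and that neighbour held 11.0%.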